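**Plan**
Isoflavone numbering is used: ring A = C4a, C5–C8, C8a; ring C = O1, C2–C4; ring B = C1'–C6'.
Cuts: first O7–Si. Then ring A is cut at C8–C8a, C5–C6, C7–C8 and C4a–C5, leaving a 2-diazoacetyl-5-aryl-4-pyranone and (triisopropylsilyloxy)ethyne. Last comes the C3–C1' aryl bond (Suzuki–Miyaura).
Enabling feature: ring A bears oxygen on C5, C7 and C8a (1,3,5 pattern). C5 maps onto a ketene carbon, C7 onto the siloxy carbon of the alkyne, C8a onto the O1-bearing C2 of a 4-pyranone, and the free pyranone C3–H becomes C4a.
Forward order: ring C comes ready-made in kojic acid, ring B is joined at the triflate stage, ring A is closed by the photochemical benzannulation, and fluoride then frees the 7-OH.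
The alkyne arm takes two steps from trimethylsilyldiazomethane, CO and TIPSOTf; the same diazoalkane also supplies C8.
Stereochemistry: the target has no stereocentre and no stereogenic double bond. The stereocentres of two cascade intermediates are erased on aromatisation.

Key step: step 10

Remark on the chemistry: rotation about the hindered C3–C1' bond is taken as fast at room temperature, so no axial descriptor is assigned to any aryl-pyranone or aryl-chromone of the route.

Step 1
Reactants: 1 kojic acid (5-hydroxy-2-(hydroxymethyl)-4H-pyran-4-one)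
Product: 2 comenic acid (5-hydroxy-4-oxo-4H-pyran-2-carboxylic acid)
Conditions: O2 (1 atm), Pd/C (cat.), aq NaOH (pH 10–11), 40 °C; then aq HCl to pH 1–2
Reagents that add atoms: dioxygen O=O
Why: Heyns-type aerobic oxidation over a noble metal takes the primary alcohol to the carboxylate in alkaline water, a long-established preparative conversion of kojic acid, while the enolic 5-OH is masked as its sodium salt.

Step 2
Reactants: 2 comenic acid
Product: 3 methyl comenate (methyl 5-hydroxy-4-oxo-4H-pyran-2-carboxylate)
Conditions: MeOH, H2SO4 (cat.), reflux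
Reagents that add atoms: methanol CO
Why: Fischer esterification in excess methanol masks the acid for the coupling and leaves the enolic 5-OH, the only remaining acidic site, free for activation.

Step 3
Reactants: 3 methyl comenate
Product: 4 methyl 4-oxo-5-(trifluoromethylsulfonyloxy)-4H-pyran-2-carboxylate
Conditions: Tf2O, pyridine, CH2Cl2, −10 to 0 °C
Reagents that add atoms: trifluoromethanesulfonic anhydride O=S(=O)(OS(=O)(=O)C(F)(F)F)C(F)(F)F
Why: O-sulfonylation of the acidic enolic hydroxyl gives an enol triflate alpha to the ring carbonyl, the activation commonly used for cross-coupling at C5 of kojic acid derivatives.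

Step 4
Reactants: 5 1,2,3,5-tetramethoxybenzene
Product: 8 2,3,4,6-tetramethoxyphenylboronic acid, via aryllithium 6 (not isolated), via lithium triisopropoxyborate 7 (not isolated)
Conditions: n-BuLi, THF, 0 °C to rt; B(O-i-Pr)3, −78 °C to rt; 1 M HCl, 0 °C (brief)
Reagents that add atoms: n-butyllithium [Li]CCCC (lithium of 6 and 7); triisopropyl borate CC(C)OB(OC(C)C)OC(C)C; water O
Why: Directed ortho-metalation removes one of the two equivalent ring protons, each flanked by two methoxy groups, and borate quench with brief cold hydrolysis is the standard route to an arylboronic acid, so no regiochemical question arises.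

Step 5
Reactants: 4 methyl 4-oxo-5-(trifluoromethylsulfonyloxy)-4H-pyran-2-carboxylate; 8 2,3,4,6-tetramethoxyphenylboronic acid (1.5 equiv)
Product: 9 methyl 4-oxo-5-(2,3,4,6-tetramethoxyphenyl)-4H-pyran-2-carboxylate
Conditions: Pd(OAc)2 (5 mol %), SPhos (10 mol %), K3PO4 (anhydrous), toluene, 80 °C
Reagents that add atoms: none
Why: Suzuki–Miyaura coupling, in which zerovalent palladium inserts readily into the electron-poor enol triflate, the bulky electron-rich biarylphosphine is the established remedy for di-ortho-substituted boronic acids, and anhydrous phosphate in toluene spares the ester, the triflate S–O bond and the base-sensitive pyranone.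

Step 6
Reactants: 9 methyl 4-oxo-5-(2,3,4,6-tetramethoxyphenyl)-4H-pyran-2-carboxylate
Product: 10 4-oxo-5-(2,3,4,6-tetramethoxyphenyl)-4H-pyran-2-carboxylic acid
Conditions: LiOH (1.2 equiv), THF–H2O, 0 °C; then 1 M HCl
Reagents that add atoms: lithium hydroxide [Li+].[OH-]
Why: Saponification at 0 °C exploits the high electrophilicity of an ester on the electron-poor ring, so acyl substitution should be complete before hydroxide can add to C6 and open the pyranone.

Step 7
Reactants: 10 4-oxo-5-(2,3,4,6-tetramethoxyphenyl)-4H-pyran-2-carboxylic acid; 11 trimethylsilyldiazomethane (1.5 equiv)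
Product: 14 2-(2-diazoacetyl)-5-(2,3,4,6-tetramethoxyphenyl)-4H-pyran-4-one, via acid chloride 12 (not isolated), via silyl diazo ketone 13 (not isolated)
Conditions: 1-chloro-N,N,2-trimethylprop-1-en-1-amine (1.05 equiv), CH2Cl2, 0 °C to rt; then 11, Et3N, THF–MeCN, 0 °C; aq NaHCO3 work-up, SiO2
Reagents that add atoms: 1-chloro-N,N,2-trimethylprop-1-en-1-amine CC(C)=C(Cl)N(C)C (chlorine of 12)
Why: Arndt–Eistert-type C-acylation of a diazoalkane, in which the acid chloride forms under neutral conditions that release neither HCl nor a Vilsmeier species toward the electron-rich ring B, the bulky silyl diazoalkane should acylate faster than it adds as a 1,3-dipole to the trisubstituted pyranone C2=C3 bond, and the labile C–Si bond of 13 is hydrolysed on work-up.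

Step 8
Reactants: 11 trimethylsilyldiazomethane; 15 triisopropylsilyl trifluoromethanesulfonate
Product: 18 1-(triisopropylsilyloxy)-2-(trimethylsilyl)ethyne, via lithiated diazoalkane 16 (not isolated), via lithium ynolate 17 (not isolated)
Conditions: n-BuLi, THF, −78 °C; CO (1 atm), −78 °C; 15, −78 to 0 °C
Reagents that add atoms: n-butyllithium [Li]CCCC (lithium of 16 and 17); carbon monoxide [C-]#[O+]
Why: Carbonylation of lithiated silyldiazomethane with loss of N2 is a known ynolate synthesis, and the hard, bulky silyl triflate should attack the ynolate at oxygen, the standard entry to siloxyalkynes, because attack at carbon would crowd two silyl groups on one atom.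

Step 9
Reactants: 18 1-(triisopropylsilyloxy)-2-(trimethylsilyl)ethyne
Product: 19 (triisopropylsilyloxy)ethyne
Conditions: K2CO3 (cat.), MeOH, 0 °C; pentane extraction, careful concentration, bulb-to-bulb distillation
Reagents that add atoms: none
Why: Methoxide-catalysed protiodesilylation of an alkynyl–SiMe3 group, routine for releasing terminal alkynes, should be selective because attack at the open SiMe3 is far faster than at the shielded O–Si(i-Pr)3, and the basic medium avoids the protonation to which ynol ethers are sensitive.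

Step 10
Reactants: 14 2-(2-diazoacetyl)-5-(2,3,4,6-tetramethoxyphenyl)-4H-pyran-4-one; 19 (triisopropylsilyloxy)ethyne (2.5 equiv)
Product: 24 5-hydroxy-3-(2,3,4,6-tetramethoxyphenyl)-7-(triisopropylsilyloxy)-4H-chromen-4-one, via pyranonylketene 20 (not isolated), via siloxycyclobutenone 21 (not isolated), via dienylketene 22 (not isolated), via cyclohexadienone 23 (not isolated)
Conditions: degassed ClCH2CH2Cl (0.1 M), hν (365 nm LED, borosilicate vessel), 20 °C until 14 is consumed; then 80 °C in the dark
Reagents that add atoms: none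
Why: Excitation of the diazo ketone expels N2 and the pyranon-2-yl carbon migrates to the carbene carbon (Wolff rearrangement, C8–C8a), giving ketene 20, whose C=C=O unit is conjugated with the pyranone C2=C3 bond. The nucleophilic CH terminus of 19 attacks the ketene carbonyl carbon and the siloxy-bearing carbon then bonds to the former carbene carbon, a polarity-matched (2+2) cycloaddition that forms C5–C6 and C7–C8 and closes the transient four-membered ring of 21. Light or the heating at 80 °C opens 21 by reversible 4π electrocyclic cleavage of the C5–C8 bond; only isomer 22, with ketene and pyranone cis on the new double bond, can react on, so the unproductive isomer is recycled through 21. Ring A then closes by a 6π disrotatory electrocyclization (six-membered carbocycle, C4a–C5) onto the pyranone C3–H carbon, an enol-ether β-carbon well matched to the electrophilic ketene, and enolisation of 23, helped by the hydrogen bond from 5-OH to the C4 carbonyl, makes the sequence irreversible. This is the photochemical diazo ketone variant of the Danheiser benzannulation, established with siloxyalkynes for alkenyl, aryl and five-membered heteroaryl diazomethyl ketones and applied here to a pyranonyl one. No stereocentre remains; the meta O5/O7 pattern follows from the ynol ether polarity, the closure site is unique because C3 is the only carbon conjugated with the migrated terminus, and irradiation at 365 nm addresses the diazo chromophore while sparing the short-wavelength pyranone band.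

Step 11
Reactants: 24 5-hydroxy-3-(2,3,4,6-tetramethoxyphenyl)-7-(triisopropylsilyloxy)-4H-chromen-4-one
Product: 25 5,7-dihydroxy-3-(2,3,4,6-tetramethoxyphenyl)-4H-chromen-4-one (CNP0259543.0)
Conditions: Bu4NF, AcOH, THF, 0 °C
Reagents that add atoms: none
Why: Fluoride-mediated cleavage of the aryl silyl ether, driven by the Si–F bond, is buffered with acetic acid so that the acidic 7-phenol is released without long exposure of the chromone to basic fluoride, and the four methyl ethers are inert.

**Compound list**
1 | kojic acid | OCc1cc(=O)c(O)co1 | starting material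
2 | comenic acid | OC(=O)c1cc(=O)c(O)co1 | intermediate
3 | methyl comenate | COC(=O)c1cc(=O)c(O)co1 | intermediate
4 | methyl 4-oxo-5-(trifluoromethylsulfonyloxy)-4H-pyran-2-carboxylate | COC(=O)c1cc(=O)c(OS(=O)(=O)C(F)(F)F)co1 | intermediate
5 | 1,2,3,5-tetramethoxybenzene | COc1cc(OC)c(OC)c(OC)c1 | starting material
6 | (2,3,4,6-tetramethoxyphenyl)lithium | [Li]c1c(OC)cc(OC)c(OC)c1OC | intermediate
7 | lithium triisopropoxy(2,3,4,6-tetramethoxyphenyl)borate | [Li+].CC(C)O[B-](OC(C)C)(OC(C)C)c1c(OC)cc(OC)c(OC)c1OC | intermediate
8 | 2,3,4,6-tetramethoxyphenylboronic acid | OB(O)c1c(OC)cc(OC)c(OC)c1OC | intermediate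
9 | methyl 4-oxo-5-(2,3,4,6-tetramethoxyphenyl)-4H-pyran-2-carboxylate | COC(=O)c1cc(=O)c(-c2c(OC)cc(OC)c(OC)c2OC)co1 | intermediate
10 | 4-oxo-5-(2,3,4,6-tetramethoxyphenyl)-4H-pyran-2-carboxylic acid | OC(=O)c1cc(=O)c(-c2c(OC)cc(OC)c(OC)c2OC)co1 | intermediate
11 | trimethylsilyldiazomethane | C[Si](C)(C)C=[N+]=[N-] | starting material
12 | 4-oxo-5-(2,3,4,6-tetramethoxyphenyl)-4H-pyran-2-carbonyl chloride | ClC(=O)c1cc(=O)c(-c2c(OC)cc(OC)c(OC)c2OC)co1 | intermediate
13 | 2-[2-diazo-2-(trimethylsilyl)acetyl]-5-(2,3,4,6-tetramethoxyphenyl)-4H-pyran-4-one | C[Si](C)(C)C(=[N+]=[N-])C(=O)c1cc(=O)c(-c2c(OC)cc(OC)c(OC)c2OC)co1 | intermediate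
14 | 2-(2-diazoacetyl)-5-(2,3,4,6-tetramethoxyphenyl)-4H-pyran-4-one | [N-]=[N+]=CC(=O)c1cc(=O)c(-c2c(OC)cc(OC)c(OC)c2OC)co1 | intermediate
15 | triisopropylsilyl trifluoromethanesulfonate | CC(C)[Si](C(C)C)(C(C)C)OS(=O)(=O)C(F)(F)F | starting material
16 | lithio(trimethylsilyl)diazomethane | [Li]C(=[N+]=[N-])[Si](C)(C)C | intermediate
17 | lithium (trimethylsilyl)ethynolate | [Li]OC#C[Si](C)(C)C | intermediate
18 | 1-(triisopropylsilyloxy)-2-(trimethylsilyl)ethyne | C[Si](C)(C)C#CO[Si](C(C)C)(C(C)C)C(C)C | intermediate
19 | (triisopropylsilyloxy)ethyne | C#CO[Si](C(C)C)(C(C)C)C(C)C | intermediate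
20 | 2-(2-oxoethenyl)-5-(2,3,4,6-tetramethoxyphenyl)-4H-pyran-4-one (pyranonylketene) | O=C=Cc1cc(=O)c(-c2c(OC)cc(OC)c(OC)c2OC)co1 | intermediate
21 | 2-[4-oxo-2-(triisopropylsilyloxy)cyclobut-2-en-1-yl]-5-(2,3,4,6-tetramethoxyphenyl)-4H-pyran-4-one (racemic) | O=C1C=C(O[Si](C(C)C)(C(C)C)C(C)C)C1c1cc(=O)c(-c2c(OC)cc(OC)c(OC)c2OC)co1 | intermediate
22 | 4-[4-oxo-5-(2,3,4,6-tetramethoxyphenyl)-4H-pyran-2-yl]-3-(triisopropylsilyloxy)buta-1,3-dien-1-one, ketene and pyranone cis on C3=C4 | O=C=C/C(O[Si](C(C)C)(C(C)C)C(C)C)=C\c1cc(=O)c(-c2c(OC)cc(OC)c(OC)c2OC)co1 | intermediate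
23 | 3-(2,3,4,6-tetramethoxyphenyl)-7-(triisopropylsilyloxy)-4aH-chromene-4,5-dione (racemic keto tautomer) | O=C1C=C(O[Si](C(C)C)(C(C)C)C(C)C)C=C2OC=C(c3c(OC)cc(OC)c(OC)c3OC)C(=O)C12 | intermediate
24 | 5-hydroxy-3-(2,3,4,6-tetramethoxyphenyl)-7-(triisopropylsilyloxy)-4H-chromen-4-one | O=c1c(-c2c(OC)cc(OC)c(OC)c2OC)coc2cc(O[Si](C(C)C)(C(C)C)C(C)C)cc(O)c12 | intermediate
25 | 5,7-dihydroxy-3-(2,3,4,6-tetramethoxyphenyl)-4H-chromen-4-one | COc1cc(OC)c(-c2coc3cc(O)cc(O)c3c2=O)c(OC)c1OC | target

Total step count: 11. Longest linear sequence: 8 steps (1, 2, 3, 5, 6, 7, 10, 11).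

**Steps most likely to fail**

1. Step 10.
- What may go wrong: the pyranone chromophore, or the chromone as it accumulates, may compete for light. Material could then drift into ring contraction or enone–alkyne photocycloaddition. The ketene may also dimerise before the alkyne traps it.
- Fallback (the same ketene made in the dark by dehydrochlorination): it sets out from 14. A silver-catalysed Wolff rearrangement in aqueous THF (AgO2CPh cat., Et3N, dark; Arndt–Eistert homologation) lets water capture ketene 20 as [4-oxo-5-(2,3,4,6-tetramethoxyphenyl)-4H-pyran-2-yl]acetic acid F1. This acid is kept cold because it is a vinylogous β-keto acid. 1-Chloro-N,N,2-trimethylprop-1-en-1-amine converts it into [4-oxo-5-(2,3,4,6-tetramethoxyphenyl)-4H-pyran-2-yl]acetyl chloride F2. Slow addition of Et3N to F2 and 19 in toluene at 80 °C regenerates 20 at low stationary concentration, where the route is rejoined. The purely thermal (2+2)/4π/6π sequence through 21, 22 and 23 should end at 24. Silver cannot be used directly beside 19, since silver salts activate siloxyalkynes; hence the detour.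

2. Step 9.
- What may go wrong: methoxide may also attack the O–Si bond, with loss of the freed ynolate by protonation. Base may trigger oxygen-to-carbon silyl migration, and the volatile alkyne may be lost on concentration.
- Fallback (carry the C-silyl group through the benzannulation and remove it from the arene): it sets out from 18, which is irradiated with 14 under the conditions of step 10. The SiMe3 group sits on the nucleophilic alkyne carbon, where it stabilises the positive charge developing on the siloxy carbon (β-silicon effect). The cascade should run via ketene 20, the C-silylated cyclobutenone F3, the C-silylated dienylketene F4 and the C-silylated cyclohexadienone F5 to 5-hydroxy-3-(2,3,4,6-tetramethoxyphenyl)-7-(triisopropylsilyloxy)-6-(trimethylsilyl)-4H-chromen-4-one F6. Ipso-protodesilylation of this phloroglucinol-type ring with CF3CO2H in CH2Cl2 at 0 °C, which aryl triisopropylsilyl ethers tolerate, returns the material to the route at 24.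

3. Step 5.
- What may go wrong: protodeboronation of the di-ortho-methoxy boronic acid may outrun the slow transmetalation at the hindered carbon. The base may also cleave the S–O bond of the triflate.
- Fallback (base-free Negishi coupling): it sets out from 6, generated from 5 as in step 4. Transmetalation with ZnCl2 in THF gives chloro(2,3,4,6-tetramethoxyphenyl)zinc F7. Coupling with 4 (Pd(OAc)2, SPhos, THF, 25–50 °C) comes back to the route at 9.

**Further compounds**
F1 | step 10 | [4-oxo-5-(2,3,4,6-tetramethoxyphenyl)-4H-pyran-2-yl]acetic acid | OC(=O)Cc1cc(=O)c(-c2c(OC)cc(OC)c(OC)c2OC)co1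
F2 | step 10 | [4-oxo-5-(2,3,4,6-tetramethoxyphenyl)-4H-pyran-2-yl]acetyl chloride | ClC(=O)Cc1cc(=O)c(-c2c(OC)cc(OC)c(OC)c2OC)co1
F3 | step 9 | 2-[4-oxo-2-(triisopropylsilyloxy)-3-(trimethylsilyl)cyclobut-2-en-1-yl]-5-(2,3,4,6-tetramethoxyphenyl)-4H-pyran-4-one (racemic) | O=C1C([Si](C)(C)C)=C(O[Si](C(C)C)(C(C)C)C(C)C)C1c1cc(=O)c(-c2c(OC)cc(OC)c(OC)c2OC)co1
F4 | step 9 | 4-[4-oxo-5-(2,3,4,6-tetramethoxyphenyl)-4H-pyran-2-yl]-3-(triisopropylsilyloxy)-2-(trimethylsilyl)buta-1,3-dien-1-one, ketene and pyranone cis on C3=C4 | O=C=C([Si](C)(C)C)/C(O[Si](C(C)C)(C(C)C)C(C)C)=C\c1cc(=O)c(-c2c(OC)cc(OC)c(OC)c2OC)co1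
F5 | step 9 | 3-(2,3,4,6-tetramethoxyphenyl)-7-(triisopropylsilyloxy)-6-(trimethylsilyl)-4aH-chromene-4,5-dione (racemic) | O=C1C([Si](C)(C)C)=C(O[Si](C(C)C)(C(C)C)C(C)C)C=C2OC=C(c3c(OC)cc(OC)c(OC)c3OC)C(=O)C12
F6 | step 9 | 5-hydroxy-3-(2,3,4,6-tetramethoxyphenyl)-7-(triisopropylsilyloxy)-6-(trimethylsilyl)-4H-chromen-4-one | O=c1c(-c2c(OC)cc(OC)c(OC)c2OC)coc2cc(O[Si](C(C)C)(C(C)C)C(C)C)c([Si](C)(C)C)c(O)c12
F7 | step 5 | chloro(2,3,4,6-tetramethoxyphenyl)zinc | Cl[Zn]c1c(OC)cc(OC)c(OC)c1OC
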